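In both earlier runs the solid X went slowly and at much the same pace: at 2.00 h, birch held 57 % and elm 55 %, a gap close to the scatter of 1.5 percentage points.

the same everywhere: X 0.20 M

| charge | E | remark | time |
|---|---|---|---|
| birch | 0.24 M | run made earlier |  |
| elm | 0.94 M | run made earlier |  |
| Friday's | 0.760 M |  | 10 h |
| Sunday's | 0.190 M |  | 10 h |
| Monday's | 0.380 M |  | 10 h |

- birch (time / h: X / %, D / %): 0.417: 88, 5; 0.667: 86, 13; 1.00: 78, 18; 2.00: 57, 40; 3.00: 36, 53; 5.00: 7, 59
- elm (time / h: X / %, D / %): 0.333: 91, 5; 1.00: 76, 21; 2.00: 55, 45; 2.50: 43, 55; 4.00: 10, 86; 5.00: 0, 100

(scatter of a reading: 1.5 percentage points)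

- X is a solid; its amount is given per volume of the solution
- the analysis behind the earlier runs scatters by 1.5 percentage points, standard deviation
- at the start none of X is in solution
- what has only dissolved of X counts as not reacted

* part of the X that has reacted (what has only dissolved counts as not reacted) at the end, Friday's
* part of the X that has reacted (what has only dissolved counts as not reacted) at the end, Sunday's
* part of the X that has reacted (what has only dissolved counts as not reacted) at the end, Monday's
* what raising the concentration of E from its lowest to its highest value here does to the part of the X that has reacted (what has only dissolved counts as not reacted) (changes below 5 percentage points count as none) (no change / it rises / it falls)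

By 5.00 h, X stood at 7 % in birch and 0 % in elm, well inside the 10 h asked for. Yet the two runs end apart. Elm's D climbed to 100 %, but between its last two readings birch's D rose 6 points while its X fell 29 points. So I read E as the limiting reagent in birch and took the reckoning from its last reading:

n = cE / (cX × D) = 0.24 M / (0.20 M × 59 %) = 2.03

I called n the price, the E taken up for each X that reacts. It carries the scatter of that reading. At this price elm's E could pay for more than its X, 231 % of it, so elm's X read 0 % at 5.00 h while birch's D stood at 59 %. For the new flasks I reckoned cE / (n × cX):

Friday's: 187 %, so 100 %

Sunday's: 46.7 %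

Monday's: 93.4 %

The forecast gave 100 %, 47 % and 94 % in that order, Monday's above mine, with the trend it rises, expecting that by the end “dissolution should be finished, and reaction should be essentially complete”.

The flasks gave 99.9 % on Friday's, 46.6 % on Sunday's and 88.8 % on Monday's; the trend was it rises, by 53 points.

    G + E ⇌ J + D (K = 0.394, k = 32.0 L mol⁻¹ h⁻¹)
    E + J ⇌ Q, settled at all times (K = 5200 L mol⁻¹)
    X ⇌ G, rate k3*(cs3 - [G]) while solid is left; crystals form when [G] > cs3 (solubility = 0.150 M, k = 0.303 h⁻¹)

One E goes into D and a second pairs with J to Q, which is the price. Friday's flask and Sunday's differ in E, and that difference is the main reason they end apart: with Sunday's E, Friday's run reached 46.6 % against its 99.9 %. Monday's flask came 4.6 points under my figure with 6.87 % of its E still free, and 6.87 % at 100 h. The neighbour of Monday's with 0.095 M of E reckons at 23.4 %, and it gave 23.9 %.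

All runs were generated by integration with made-up constants, noise included.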